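## Analysis of the target

The target is a twofold-symmetric bis-quinone with two identical, fully substituted 1,4-benzoquinone rings (ring A and ring B). In quinone numbering each ring has carbonyls at C1 and C4, a hydroxyl at C2, a methoxy group at C5 and a methyl group at C6. The rings are joined through their C3 atoms by an unbranched saturated chain of fourteen carbons (C1' to C14'). There are no stereocentres and no double-bond geometry to control.

The sensitive groups are the quinones (reducible, electrophilic, incompatible with organometallic reagents and reducing metals), the acidic 2-hydroxyquinone (a vinylogous carboxylic acid) and the C5 methoxy group (a vinylogous ester that nucleophiles can exchange or hydrolyse). The carbon skeleton is simple; the difficulty is regiochemical. The oxygen substituents at C2 and C5 sit in electronically equivalent vinylogous positions and differ only in their neighbours (chain at C3, methyl at C6), so a late hydrolysis or methylation cannot tell them apart, and every operation has to succeed on both rings. The rings are therefore carried as protected tetra-oxygenated arenes in which the future C2 oxygen already bears a group other than methyl, and the quinones are released last.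

The strategy rests on the C7'–C8' bond. It bisects the tether, so the molecule is a head-to-head dimer of two identical 7-arylheptyl halves, and one bond between two like carbons completes the whole skeleton.

## Retrosynthetic reasoning

Arene positions below are numbered with the chain-bearing carbon as C1; arene C6 becomes quinone C2 (OH), arene C2 and C5 become the quinone carbonyls, and arene C3 keeps its methoxy group.

**16 to 15.** The two O–acetyl bonds are cut first. In 15 the acetate sits on a quinone and is a vinylogous mixed anhydride, so mild methanolysis should cleave it at the acyl carbon. Methoxide exchange at the neighbouring methoxy group is degenerate in methanol, so the last step carries no regiochemical risk.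

**15 to 14 to 13 to 12.** The quinone carbonyls are traced back to the para-related methoxy groups at arene C2 and C5 of 14 (oxidative demethylation). The acetate is what makes this selective. A free phenol at C6, as in 13, would be oxidised across its own para methoxy group at C3, giving a dimethoxyquinone whose two methoxy groups cannot be distinguished afterwards. Acylation turns the C6 oxygen into a poor donor and leaves C2/C5 as the only oxidisable para pair. If oxidation instead took the adjacent C2/C3 pair, the resulting ortho-quinone acetate would tautomerise, after loss of the acetyl group, to the same hydroxyquinone 16. The acetates come from bis-phenol 13, and 13 from the bis-acetal 12, because an acetal, unlike an aryl ester or a free phenol, is inert to the organolithium and low-valent nickel chemistry used earlier.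

**12 to two molecules of 11.** The C7'–C8' bond is cut. It is the only disconnection that gives two identical fragments, so no bifunctional linker has to be differentiated and no statistical mixture of mono- and bis-adducts arises at the ring. The bond lies six atoms from any functionality, so the arene substituents have no influence on it. Both carbons are taken as electrophiles (primary bromides) and joined reductively under nickel catalysis with a metal reductant. With a single electrophile only one coupling product is possible.

**11 to 8 and 9.** The aryl–C1' bond is cut. Arene 8 has one ring hydrogen left, flanked by a methoxy and a methoxymethoxy group, so directed lithiation is unambiguous. Alkylation with an excess of the symmetric dibromide 9 installs the seven-carbon arm with its terminal bromide in one operation.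

**8 to 7 to 5 to 3.** The C6 oxygen is traced through phenol 7 to a formyl group (aryl migration in a peracid oxidation of aldehyde 5). The formyl group is introduced by electrophilic substitution of 3 at the free position that is para to one methoxy group and ortho to another. This places the oxygen exactly where the later hydroxyl is needed and keeps it distinct from the three methyl ethers.

**3 to 1.** The ring methyl is cut off. In 1 the hydrogen between two methoxy groups is the most acidic, so lithiation and methylation place the methyl group between them, as required for quinone C6.

## Alternatives that were turned down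

**Alternative 1: building both rings from acyclic carbon by Michael–Claisen annulation.**
- Disconnection: in each ring the bond from the chain-bearing carbon to its neighbour and the bond from the methyl-bearing carbon to an oxygenated carbon are cut. This leads to (4E,20E)-tetracosa-4,20-diene-3,22-dione A1 and two molecules of dimethyl malonate A2.
- Forward key step: with NaOMe in methanol, A2 adds twice in conjugate fashion to A1, and each ethyl-ketone enolate then closes onto a malonate ester carbonyl. The product is the bis(cyclohexane-1,3-dione) ester A3, a mixture of diastereomers.
- For it: four carbon–carbon bonds and both rings form in one flask from cheap acyclic material, with the ring methyl and the tether in place and no protecting groups or organolithium chemistry. On bond-forming efficiency in the key step it is stronger than the chosen route.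
- Against it: A3 has only two oxygens per ring, both on the carbons flanking the methyl group, and is at the cyclohexanedione oxidation level. After decarboxylation and aromatisation, two further oxygens must be introduced next to the chain. One of two symmetry-equivalent resorcinol oxygens must then become the methyl ether and the other a carbonyl, which is the same undifferentiated-oxygen problem the target poses, left unsolved and doubled.
- Comparison: the end-game would be long and poorly controlled. The chosen route takes three ring oxygens from compound 1 and fixes the hydroxyl/methoxy distinction with a protecting group, so four predictable steps follow its key step.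

**Alternative 2: squarate-based double electrocyclic ring expansion.**
- Disconnection: each six-membered ring is opened at the bond between the hydroxyl-bearing carbon next to the methyl group and the tert-butoxy-bearing carbon. This traces each ring to a four-membered squaric acid derivative plus a two-carbon alkenyl unit and leads to the tethered bis(cyclobutenone) A4.
- Forward key step: thermolysis of A4 (refluxing xylene) opens both four-membered rings to dienylketenes, which undergo six-electron electrocyclic closure and tautomerise to the bis-hydroquinone A5. Oxidation and acid removal of the tert-butyl groups would then give 16.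
- For it: the whole oxygen pattern, including the hydroxyl/methoxy distinction (tert-butyl against methyl ether), is programmed by the building blocks, and the end-game is two mild steps without a cerium oxidation. On regiocontrol of the ring oxygens and on end-game length it is as strong as or stronger than the chosen route.
- Against it: A4 requires a doubly metalated, alkoxy-substituted bis-alkenyl tether to add twice, and site-selectively, to an unsymmetrical squaric-acid-derived dione. Both partners need multistep preparation. Two thermal cascades must both succeed in one molecule, and the tert-butyl enol ethers may lose isobutene on heating.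
- Comparison: the chosen route offers intermediates anchored in commercial aromatics and robust reactions, with the risk confined to one carbon–carbon bond formation.

**Alternative 3: two-directional cross-metathesis of an allylarene.**
- Disconnection: the C2'=C3' and C12'=C13' bonds of an unsaturated tether are cut. This leads to two molecules of 2-allyl-3,4,6-trimethoxy-5-methylphenyl acetate A6 and dodeca-1,11-diene A7. A6 would come from phenol 7 of the present route by O-allylation, aromatic Claisen rearrangement into its only free ortho position and acetylation.
- Forward key step: double cross-metathesis of A6 with A7 using the second-generation Grubbs catalyst RuCl2(=CHPh)(H2IMes)(PCy3), with loss of ethylene, to the diene diacetate A8. Hydrogenation, cerium oxidation and methanolysis would follow.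
- For it: the Claisen step is regiochemically unambiguous, the acetate is already in place so no protecting-group exchange is needed, the aryllithium alkylation is avoided, and the overall length is about the same (ten steps). On those points it is at least as strong as the chosen route.
- Against it: both partners are unhindered terminal olefins of similar reactivity, so the key step is statistical. Self-metathesis of A6, oligomerisation of A7 and mono-coupled product all compete, and A6 can isomerise to the propenyl arene under ruthenium hydride formation. The valuable arene would have to be used in large excess.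
- Comparison: the chosen homocoupling has one electrophile and therefore one possible coupling product, which is the advantage it offers in exchange for the extra protecting-group steps.

Key step: step 6

Assumption: the target is taken as the 2-hydroxy-1,4-benzoquinone tautomer drawn in its SMILES; it has no stereocentres.

## Route

Step 1
Reactants: 1 1,2,4-trimethoxybenzene
Product: 3 1,2,4-trimethoxy-3-methylbenzene, via (2,3,6-trimethoxyphenyl)lithium 2 (not isolated)
Conditions: n-BuLi, THF, 0 °C to rt; then MeI, 0 °C to rt
Reagents that add atoms: iodomethane, CI
Why: Directed ortho-metalation: the hydrogen between the two methoxy groups of 1 is the most acidic, so lithiation should give 2 selectively, and SN2 methylation then gives 3.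

Step 2
Reactants: 3 1,2,4-trimethoxy-3-methylbenzene
Product: 5 2,4,5-trimethoxy-3-methylbenzaldehyde, via 1-[chloro(methoxy)methyl]-2,4,5-trimethoxy-3-methylbenzene 4 (not isolated)
Conditions: Cl2CHOMe, TiCl4, CH2Cl2, -10 to 0 °C; then ice/H2O
Reagents that add atoms: dichloromethyl methyl ether, COC(Cl)Cl; water, O
Why: Rieche formylation (electrophilic aromatic substitution): attack is expected at the free position para to one methoxy group and ortho to another, since the other free position has only one ortho methoxy and a para methyl to stabilise the arenium ion; aqueous work-up hydrolyses chloro ether 4 to the aldehyde.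

Step 3
Reactants: 5 2,4,5-trimethoxy-3-methylbenzaldehyde
Product: 7 2,4,5-trimethoxy-3-methylphenol, via 2,4,5-trimethoxy-3-methylphenyl formate 6 (not isolated)
Conditions: mCPBA, CH2Cl2, 0 °C to rt; aq NaHCO3/Na2S2O3 wash; crude 6, K2CO3 (cat.), MeOH, rt, argon
Reagents that add atoms: 3-chloroperoxybenzoic acid, OOC(=O)c1cccc(Cl)c1
Why: Baeyer–Villiger (Dakin-type) oxidation: the electron-rich aryl group migrates in preference to hydride, giving formate 6, which mild methanolysis cleaves; the peracid is removed before the oxidation-prone phenol is set free.

Step 4
Reactants: 7 2,4,5-trimethoxy-3-methylphenol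
Product: 8 1,2,4-trimethoxy-5-(methoxymethoxy)-3-methylbenzene
Conditions: MOMCl, i-Pr2NEt, CH2Cl2, 0 °C to rt
Reagents that add atoms: chloromethyl methyl ether, COCCl
Why: O-alkylation of the phenol with a reactive alpha-chloro ether; the acetal masks the acidic OH against the organolithium and nickel steps and is a strong ortho-directing group for step 5.

Step 5
Reactants: 8 1,2,4-trimethoxy-5-(methoxymethoxy)-3-methylbenzene; 9 1,7-dibromoheptane (5 equiv)
Product: 11 1-(7-bromoheptyl)-2,3,5-trimethoxy-6-(methoxymethoxy)-4-methylbenzene, via [2,3,5-trimethoxy-6-(methoxymethoxy)-4-methylphenyl]lithium 10 (not isolated)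
Conditions: n-BuLi, TMEDA, THF, -20 to 0 °C; then added to 9 in THF, -78 °C to rt
Reagents that add atoms: none
Why: Directed ortho-metalation then SN2 alkylation: the only ring hydrogen of 8 lies between the methoxy and methoxymethoxy groups, so the site is unambiguous; inverse addition into excess 9 should suppress double arylation, and surplus 9 is recovered by distillation.

Step 6
Reactants: 11 1-(7-bromoheptyl)-2,3,5-trimethoxy-6-(methoxymethoxy)-4-methylbenzene (two molecules)
Product: 12 1,14-bis[2,3,5-trimethoxy-6-(methoxymethoxy)-4-methylphenyl]tetradecane
Conditions: NiCl2(dme) (5 mol %), 4,4',4''-tri-tert-butyl-2,2':6',2''-terpyridine (5 mol %), Mn powder, DMF, 40 °C, argon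
Reagents that add atoms: none
Why: Nickel-catalysed reductive homocoupling of an unactivated primary alkyl bromide with a metal powder reductant, a known reaction type. Manganese reduces the divalent nickel precatalyst to a low-valent terpyridine–nickel species, which abstracts bromine from 11 to give a primary alkyl radical. An alkylnickel species formed in the same way captures the radical, and the resulting dialkyl trivalent nickel reductively eliminates the C7'–C8' bond; manganese then regenerates the low-valent catalyst. No ring is closed and no stereocentre is formed. The step must outrun beta-hydride elimination and hydrodehalogenation of the alkylnickel intermediate. The tridentate terpyridine leaves no free cis site for beta-hydride elimination, the unhindered primary bromide is activated quickly, and dry DMF with the phenol masked as its acetal removes proton sources. With one electrophile only one coupling product can form, and the hexasubstituted arene, its methyl ethers and the acetal should be inert to low-valent nickel under these mild conditions.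

Step 7
Reactants: 12 1,14-bis[2,3,5-trimethoxy-6-(methoxymethoxy)-4-methylphenyl]tetradecane
Product: 13 1,14-bis(2-hydroxy-3,5,6-trimethoxy-4-methylphenyl)tetradecane
Conditions: conc. HCl (cat.), MeOH/THF, 50 °C, argon
Reagents that add atoms: none
Why: Acid-catalysed acetal exchange: the protonated methoxymethyl ether releases the phenol and methanol traps the oxocarbenium ion as dimethoxymethane; aryl methyl ethers are stable to these conditions.

Step 8
Reactants: 13 1,14-bis(2-hydroxy-3,5,6-trimethoxy-4-methylphenyl)tetradecane
Product: 14 1,14-bis(2-acetoxy-3,5,6-trimethoxy-4-methylphenyl)tetradecane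
Conditions: Ac2O, pyridine, DMAP (cat.), CH2Cl2, rt
Reagents that add atoms: acetic anhydride, CC(=O)OC(C)=O
Why: DMAP-catalysed acylation of the hindered phenol; the acetate makes this oxygen a poor electron donor so that it cannot take part in the quinone-forming oxidation.

Step 9
Reactants: 14 1,14-bis(2-acetoxy-3,5,6-trimethoxy-4-methylphenyl)tetradecane
Product: 15 1,14-bis(2-acetoxy-5-methoxy-4-methyl-3,6-dioxocyclohexa-1,4-dien-1-yl)tetradecane
Conditions: (NH4)2Ce(NO3)6, MeCN/CH2Cl2/H2O, 0 °C
Reagents that add atoms: water, O
Why: Oxidative demethylation by tetravalent cerium: water attacks the arene radical cation at methoxy-bearing carbons, and with the third oxygen acylated only the methoxy groups flanking the chain and the methyl on opposite sides are para-related donors; oxidation across the adjacent methoxy pair would give an ortho-quinone acetate that converges on the same hydroxyquinone after step 10.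

Step 10
Reactants: 15 1,14-bis(2-acetoxy-5-methoxy-4-methyl-3,6-dioxocyclohexa-1,4-dien-1-yl)tetradecane
Product: 16 3,3'-(tetradecane-1,14-diyl)bis(2-hydroxy-5-methoxy-6-methylcyclohexa-2,5-diene-1,4-dione) (target, CNP0278640.0)
Conditions: K2CO3, MeOH/THF, 0 °C; then 1 M HCl
Reagents that add atoms: none
Why: Methanolysis of a vinylogous mixed anhydride: methoxide attacks the acetyl carbonyl and releases the stabilised hydroxyquinone anion; methoxide exchange at the ring methoxy group is degenerate in methanol, and acidification returns the neutral hydroxyquinone.

## Compound list

1 | 1,2,4-trimethoxybenzene | COc1ccc(OC)c(OC)c1 | starting material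
2 | (2,3,6-trimethoxyphenyl)lithium | [Li]c1c(OC)ccc(OC)c1OC | intermediate
3 | 1,2,4-trimethoxy-3-methylbenzene | COc1ccc(OC)c(OC)c1C | intermediate
4 | 1-[chloro(methoxy)methyl]-2,4,5-trimethoxy-3-methylbenzene | COC(Cl)c1cc(OC)c(OC)c(C)c1OC | intermediate
5 | 2,4,5-trimethoxy-3-methylbenzaldehyde | O=Cc1cc(OC)c(OC)c(C)c1OC | intermediate
6 | 2,4,5-trimethoxy-3-methylphenyl formate | O=COc1cc(OC)c(OC)c(C)c1OC | intermediate
7 | 2,4,5-trimethoxy-3-methylphenol | Oc1cc(OC)c(OC)c(C)c1OC | intermediate
8 | 1,2,4-trimethoxy-5-(methoxymethoxy)-3-methylbenzene | COCOc1cc(OC)c(OC)c(C)c1OC | intermediate
9 | 1,7-dibromoheptane | BrCCCCCCCBr | starting material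
10 | [2,3,5-trimethoxy-6-(methoxymethoxy)-4-methylphenyl]lithium | [Li]c1c(OC)c(OC)c(C)c(OC)c1OCOC | intermediate
11 | 1-(7-bromoheptyl)-2,3,5-trimethoxy-6-(methoxymethoxy)-4-methylbenzene | BrCCCCCCCc1c(OC)c(OC)c(C)c(OC)c1OCOC | intermediate
12 | 1,14-bis[2,3,5-trimethoxy-6-(methoxymethoxy)-4-methylphenyl]tetradecane | COCOc1c(OC)c(C)c(OC)c(OC)c1CCCCCCCCCCCCCCc1c(OCOC)c(OC)c(C)c(OC)c1OC | intermediate
13 | 1,14-bis(2-hydroxy-3,5,6-trimethoxy-4-methylphenyl)tetradecane | Oc1c(OC)c(C)c(OC)c(OC)c1CCCCCCCCCCCCCCc1c(O)c(OC)c(C)c(OC)c1OC | intermediate
14 | 1,14-bis(2-acetoxy-3,5,6-trimethoxy-4-methylphenyl)tetradecane | CC(=O)Oc1c(OC)c(C)c(OC)c(OC)c1CCCCCCCCCCCCCCc1c(OC(C)=O)c(OC)c(C)c(OC)c1OC | intermediate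
15 | 1,14-bis(2-acetoxy-5-methoxy-4-methyl-3,6-dioxocyclohexa-1,4-dien-1-yl)tetradecane | COC1=C(C)C(=O)C(OC(C)=O)=C(CCCCCCCCCCCCCCC2=C(OC(C)=O)C(=O)C(C)=C(OC)C2=O)C1=O | intermediate
16 | 3,3'-(tetradecane-1,14-diyl)bis(2-hydroxy-5-methoxy-6-methylcyclohexa-2,5-diene-1,4-dione) | COC1=C(C)C(=O)C(O)=C(CCCCCCCCCCCCCCC2=C(O)C(=O)C(C)=C(OC)C2=O)C1=O | target

## Step count and least certain steps

Total: 10 steps. Longest linear sequence: 10 steps, from 1 to 16.

**Step 6 (key step).** The most likely failure is hydrodehalogenation of the alkylnickel intermediate (by adventitious proton sources) or beta-hydride elimination to the terminal alkene. Both are unimolecular and gain ground over the bimolecular coupling when the manganese surface is passivated and the catalyst turns over slowly. Fallback, setting out from 11: one portion is converted with magnesium turnings in THF into {7-[2,3,5-trimethoxy-6-(methoxymethoxy)-4-methylphenyl]heptyl}magnesium bromide F1, which is coupled with a second equivalent of 11 under Li2CuCl4 catalysis in THF at 0 °C (copper-catalysed Grignard–alkyl bromide coupling). This polar, non-reductive coupling forms the same C7'–C8' bond and returns to the route at 12.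

**Step 5.** The hindered, di-ortho-substituted aryllithium 10 is a sluggish SN2 nucleophile. It may act as a base (E2 on 9, returning 8) or attack product 11 a second time, giving a 1,7-diarylheptane. Fallback, setting out from 8: lithiation as before and quenching with iodine should give 1-iodo-2,3,5-trimethoxy-6-(methoxymethoxy)-4-methylbenzene F2. Sonogashira coupling of F2 with commercial hept-6-yn-1-ol (Pd(PPh3)2Cl2, CuI, Et3N, 60 °C) gives 7-[2,3,5-trimethoxy-6-(methoxymethoxy)-4-methylphenyl]hept-6-yn-1-ol F3. Hydrogenation (H2, Pd/C, EtOAc) gives 7-[2,3,5-trimethoxy-6-(methoxymethoxy)-4-methylphenyl]heptan-1-ol F4, and Appel bromination (CBr4, PPh3, imidazole, CH2Cl2, 0 °C) returns to the route at 11.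

**Step 9.** In the strongly acidic nitrate medium the acetyl group may be partly lost before oxidation, and the freed phenol would then be oxidised across its own para methoxy group to the isomeric dimethoxyquinone. The electron-rich rings may also be nitrated or over-oxidised, and the second ring may lag because the lipophilic bis-arene dissolves poorly. Fallback, setting out from 13: benzoylation (BzCl, pyridine, DMAP) gives the more acid-stable 1,14-bis(2-benzoyloxy-3,5,6-trimethoxy-4-methylphenyl)tetradecane F5. Oxidation with PhI(OCOCF3)2 in MeCN/H2O, a two-electron trivalent iodine oxidant free of nitric acid, gives 1,14-bis(2-benzoyloxy-5-methoxy-4-methyl-3,6-dioxocyclohexa-1,4-dien-1-yl)tetradecane F6. Methanolysis with K2CO3 in MeOH returns to the route at 16.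

**Step 10.** Methoxide may add to the quinone ring and displace acetate by addition–elimination (giving a dimethoxyquinone), or the quinone may degrade in base before the stabilised anion forms. Fallback, setting out from 15: reduction with Na2S2O4 (EtOAc/H2O) gives 1,14-bis(2-acetoxy-3,6-dihydroxy-5-methoxy-4-methylphenyl)tetradecane F7, in which the ester is an ordinary aryl acetate. K2CO3 in degassed MeOH under argon then gives 3,3'-(tetradecane-1,14-diyl)bis(5-methoxy-6-methylbenzene-1,2,4-triol) F8, and exposure of the acidified solution to air re-oxidises it to 16.

## Further compounds

F1 | step 6 | {7-[2,3,5-trimethoxy-6-(methoxymethoxy)-4-methylphenyl]heptyl}magnesium bromide | Br[Mg]CCCCCCCc1c(OC)c(OC)c(C)c(OC)c1OCOC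
F2 | step 5 | 1-iodo-2,3,5-trimethoxy-6-(methoxymethoxy)-4-methylbenzene | COCOc1c(I)c(OC)c(OC)c(C)c1OC
F3 | step 5 | 7-[2,3,5-trimethoxy-6-(methoxymethoxy)-4-methylphenyl]hept-6-yn-1-ol | COCOc1c(C#CCCCCCO)c(OC)c(OC)c(C)c1OC
F4 | step 5 | 7-[2,3,5-trimethoxy-6-(methoxymethoxy)-4-methylphenyl]heptan-1-ol | COCOc1c(CCCCCCCO)c(OC)c(OC)c(C)c1OC
F5 | step 9 | 1,14-bis(2-benzoyloxy-3,5,6-trimethoxy-4-methylphenyl)tetradecane | O=C(Oc1c(OC)c(C)c(OC)c(OC)c1CCCCCCCCCCCCCCc1c(OC(=O)c2ccccc2)c(OC)c(C)c(OC)c1OC)c1ccccc1
F6 | step 9 | 1,14-bis(2-benzoyloxy-5-methoxy-4-methyl-3,6-dioxocyclohexa-1,4-dien-1-yl)tetradecane | COC1=C(C)C(=O)C(OC(=O)c3ccccc3)=C(CCCCCCCCCCCCCCC2=C(OC(=O)c3ccccc3)C(=O)C(C)=C(OC)C2=O)C1=O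
F7 | step 10 | 1,14-bis(2-acetoxy-3,6-dihydroxy-5-methoxy-4-methylphenyl)tetradecane | CC(=O)Oc1c(O)c(C)c(OC)c(O)c1CCCCCCCCCCCCCCc1c(O)c(OC)c(C)c(O)c1OC(C)=O
F8 | step 10 | 3,3'-(tetradecane-1,14-diyl)bis(5-methoxy-6-methylbenzene-1,2,4-triol) | Oc1c(O)c(C)c(OC)c(O)c1CCCCCCCCCCCCCCc1c(O)c(OC)c(C)c(O)c1O
A1 | alternative 1 | (4E,20E)-tetracosa-4,20-diene-3,22-dione | CCC(=O)/C=C/CCCCCCCCCCCCCC/C=C/C(=O)CC
A2 | alternative 1 | dimethyl malonate | COC(=O)CC(=O)OC
A3 | alternative 1 | dimethyl 6,6'-(tetradecane-1,14-diyl)bis(3-methyl-2,4-dioxocyclohexane-1-carboxylate), diastereomer mixture | COC(=O)C1C(=O)C(C)C(=O)CC1CCCCCCCCCCCCCCC1CC(=O)C(C)C(=O)C1C(=O)OC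
A4 | alternative 2 | 4,4'-(1,18-di-tert-butoxyoctadeca-1,17-diene-2,17-diyl)bis(4-hydroxy-3-methoxy-2-methylcyclobut-2-en-1-one), stereoisomer mixture | COC1=C(C)C(=O)C1(O)C(=COC(C)(C)C)CCCCCCCCCCCCCCC(=COC(C)(C)C)C1(O)C(OC)=C(C)C1=O
A5 | alternative 2 | 1,14-bis(2-tert-butoxy-3,6-dihydroxy-5-methoxy-4-methylphenyl)tetradecane | COc1c(C)c(O)c(OC(C)(C)C)c(CCCCCCCCCCCCCCc2c(O)c(OC)c(C)c(O)c2OC(C)(C)C)c1O
A6 | alternative 3 | 2-allyl-3,4,6-trimethoxy-5-methylphenyl acetate | CC(=O)Oc1c(OC)c(C)c(OC)c(OC)c1CC=C
A7 | alternative 3 | dodeca-1,11-diene | C=CCCCCCCCCC=C
A8 | alternative 3 | (2E,12E)-tetradeca-2,12-diene-1,14-diylbis(3,4,6-trimethoxy-5-methyl-2,1-phenylene) diacetate | CC(=O)Oc1c(OC)c(C)c(OC)c(OC)c1C/C=C/CCCCCCCC/C=C/Cc1c(OC(C)=O)c(OC)c(C)c(OC)c1OC
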